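The pyran ring (ring C) of the isoflavan is disconnected at O1–C2 and C3–C4. Ring A carries O1 and C4 on adjacent carbons (C8a, C4a), so it is a latent ortho-quinone methide, and C3 is alpha to C2, which can be an aldehyde carbon. An amine-catalysed formal [4+2] reaction between this quinone methide and the enamine of 2-(2,3,4,6-tetramethoxyphenyl)acetaldehyde forms C3–C4 (Michael addition, setting C3) and O1–C2 (hemiacetal) in one operation. The lactol carbon is then reduced to CH2. The quinone (ring B) is unveiled last, by hydroxylation of the one free position of ring B and oxidative demethylation.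

Key step: step 5

Remark: lactol 11 is expected as a mixture of C2 epimers, which is immaterial because C2 becomes CH2 in step 6; starting materials 1 and 5 are taken as catalogue chemicals.

Step 1
Reactants: 1 1,2,3,5-tetramethoxybenzene
Product: 3 2-(2,3,4,6-tetramethoxyphenyl)ethan-1-ol, via aryllithium 2 (not isolated)
Conditions: n-BuLi (1.05 equiv), THF, 0 °C to rt; then ethylene oxide, 0 °C to rt; H2O
Reagents that add atoms: ethylene oxide C1CO1
Why: Directed ortho-lithiation removes a C–H flanked by two methoxy groups (the two such positions are equivalent by symmetry), and the aryllithium opens the epoxide to give the 2-arylethanol.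

Step 2
Reactants: 3 2-(2,3,4,6-tetramethoxyphenyl)ethan-1-ol
Product: 4 2-(2,3,4,6-tetramethoxyphenyl)acetaldehyde
Conditions: DMP (1,1,1-triacetoxy-1,1-dihydro-1,2-benziodoxol-3(1H)-one), CH2Cl2, 0 °C to rt; used without storage
Reagents that add atoms: none
Why: Periodinane oxidation of a primary alcohol should stop cleanly at the aldehyde under neutral, non-enolising conditions that the electron-rich arene tolerates.

Step 3
Reactants: 5 2,3,4-trimethoxyphenol
Product: 6 6-[(dimethylamino)methyl]-2,3,4-trimethoxyphenol
Conditions: aq. Me2NH, aq. CH2O, EtOH, rt to 60 °C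
Reagents that add atoms: formaldehyde C=O; dimethylamine CNC
Why: Mannich reaction of a phenol whose para position is blocked by OMe, so the hydrogen-bonded iminium ion should be delivered to the single free ortho carbon.

Step 4
Reactants: 6 6-[(dimethylamino)methyl]-2,3,4-trimethoxyphenol
Product: 7 (2-hydroxy-3,4,5-trimethoxyphenyl)-N,N,N-trimethylmethanaminium iodide
Conditions: MeI, acetone, rt
Reagents that add atoms: iodomethane CI
Why: Menshutkin quaternisation (SN2) of the benzylic tertiary amine; without base the phenol is not methylated, and the salt should be a bench-stable quinone methide precursor.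

Step 5
Reactants: 4 2-(2,3,4,6-tetramethoxyphenyl)acetaldehyde (1.5 equiv); 7 (2-hydroxy-3,4,5-trimethoxyphenyl)-N,N,N-trimethylmethanaminium iodide
Product: 11 (3S)-6,7,8-trimethoxy-3-(2,3,4,6-tetramethoxyphenyl)-3,4-dihydro-2H-chromen-2-ol (lactol as a mixture of C2 epimers), via o-quinone methide 8 (not isolated), via enamine 9 (not isolated), via hydroxy aldehyde 10 (not isolated)
Conditions: (S)-α,α-diphenylprolinol trimethylsilyl ether (20 mol%), K2CO3 (1.2 equiv), MeCN, 0 °C to rt
Reagents that add atoms: none
Why: K2CO3 deprotonates the phenol of 7 and the betaine expels NMe3 (E1cB, helped by the methoxy group para to the benzylic carbon) to release o-quinone methide 8 slowly, while 4 and the amine form the (E)-enamine 9. The enamine carbon adds to the exocyclic CH2 of 8 (Michael addition, re-aromatising ring A: C3–C4 bond), the iminium ion is hydrolysed to 10, and the liberated phenol O1 adds to the aldehyde carbon (6-exo-trig hemiacetalisation: O1–C2 bond, ring C closed), overall a formal hetero-[4+2] annulation. The closest known reaction type is the amine-catalysed Michael addition/hemiacetalisation of aldehydes with quinone methides generated in situ, which gives chroman-2-ols. C3 is set by the catalyst: the C(Ph)2OSiMe3 group blocks one face of the s-trans (E)-enamine, so 8 approaches the open face, which corresponds to 3S for the (S)-catalyst; C2 forms as an epimeric mixture and is irrelevant. The step needs C-alkylation of the enamine to outrun N-alkylation of the catalyst and self-condensation of 8, which slow release of 8, an excess of 4 and the hindered amine should secure; regiochemistry is fixed because only the CH2 of 8 is electrophilic. The 2,6-dimethoxyaryl group is twisted out of the enol plane and the aldehyde is masked as the lactol, which should protect C3 from epimerisation.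

Step 6
Reactants: 11 (3S)-6,7,8-trimethoxy-3-(2,3,4,6-tetramethoxyphenyl)-3,4-dihydro-2H-chromen-2-ol
Product: 13 (3S)-6,7,8-trimethoxy-3-(2,3,4,6-tetramethoxyphenyl)-3,4-dihydro-2H-chromene, via oxocarbenium ion 12 (not isolated)
Conditions: Et3SiH (5 equiv), BF3·OEt2 (2 equiv), CH2Cl2, −78 to −40 °C
Reagents that add atoms: none
Why: Ionic hydrogenation: BF3 ionises the lactol to the cyclic oxocarbenium ion, which excess silane should trap at low temperature faster than the C3 proton is lost, so C2 becomes CH2 with the O1–C2 bond and the C3 configuration retained.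

Step 7
Reactants: 13 (3S)-6,7,8-trimethoxy-3-(2,3,4,6-tetramethoxyphenyl)-3,4-dihydro-2H-chromene
Product: 16 2,3,4,6-tetramethoxy-5-[(3S)-6,7,8-trimethoxy-3,4-dihydro-2H-chromen-3-yl]phenol, via aryllithium 14 (not isolated), via arylboronate 15 (not isolated)
Conditions: n-BuLi (1.3 equiv), THF, 0 °C; B(OMe)3, −78 °C to rt; then AcOH, 30% aq. H2O2, 0 °C
Reagents that add atoms: hydrogen peroxide OO
Why: Directed ortho-metalation should occur selectively at the only C–H flanked by two methoxy groups (C5' of ring B; the ring A C–H has one methoxy neighbour), and borylation followed by boronate oxidation (1,2-aryl shift to oxygen) gives the phenol without touching C3.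

Step 8
Reactants: 16 2,3,4,6-tetramethoxy-5-[(3S)-6,7,8-trimethoxy-3,4-dihydro-2H-chromen-3-yl]phenol
Product: 17 2,3,5-trimethoxy-6-[(3S)-6,7,8-trimethoxy-3,4-dihydro-2H-chromen-3-yl]cyclohexa-2,5-diene-1,4-dione (target)
Conditions: PhI(OAc)2 (1.1 equiv), MeCN/H2O, 0 °C
Reagents that add atoms: water O
Why: Oxidative demethylation of a para-methoxyphenol: the phenol is oxidised by the iodane, water adds at C2' (para to the phenol oxygen, bearing OMe) and methanol is lost to give the para-quinone, while ring A has no free phenol and should stay intact, as should C3.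

Compound list
1 | 1,2,3,5-tetramethoxybenzene | COc1cc(OC)c(OC)c(OC)c1 | starting material
2 | (2,3,4,6-tetramethoxyphenyl)lithium (not isolated) | [Li]c1c(OC)cc(OC)c(OC)c1OC | intermediate
3 | 2-(2,3,4,6-tetramethoxyphenyl)ethan-1-ol | OCCc1c(OC)cc(OC)c(OC)c1OC | intermediate
4 | 2-(2,3,4,6-tetramethoxyphenyl)acetaldehyde | O=CCc1c(OC)cc(OC)c(OC)c1OC | intermediate
5 | 2,3,4-trimethoxyphenol | COc1ccc(O)c(OC)c1OC | starting material
6 | 6-[(dimethylamino)methyl]-2,3,4-trimethoxyphenol | CN(C)Cc1cc(OC)c(OC)c(OC)c1O | intermediate
7 | (2-hydroxy-3,4,5-trimethoxyphenyl)-N,N,N-trimethylmethanaminium iodide | C[N+](C)(C)Cc1cc(OC)c(OC)c(OC)c1O.[I-] | intermediate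
8 | 2,3,4-trimethoxy-6-methylidenecyclohexa-2,4-dien-1-one, the o-quinone methide of ring A (not isolated) | C=C1C=C(OC)C(OC)=C(OC)C1=O | intermediate
9 | (E)-enamine of 4 with (S)-α,α-diphenylprolinol trimethylsilyl ether (not isolated) | C[Si](C)(C)OC(c1ccccc1)(c1ccccc1)[C@@H]1CCCN1/C=C/c1c(OC)cc(OC)c(OC)c1OC | intermediate
10 | (2S)-3-(2-hydroxy-3,4,5-trimethoxyphenyl)-2-(2,3,4,6-tetramethoxyphenyl)propanal (not isolated) | COc1cc(OC)c(OC)c(OC)c1[C@@H](C=O)Cc1cc(OC)c(OC)c(OC)c1O | intermediate
11 | (3S)-6,7,8-trimethoxy-3-(2,3,4,6-tetramethoxyphenyl)-3,4-dihydro-2H-chromen-2-ol (C2 epimers) | COc1cc(OC)c(OC)c(OC)c1[C@H]1C(O)Oc2c(cc(OC)c(OC)c2OC)C1 | intermediate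
12 | (3S)-6,7,8-trimethoxy-3-(2,3,4,6-tetramethoxyphenyl)-3,4-dihydrochromenylium, the oxocarbenium ion (not isolated) | COc1cc(OC)c(OC)c(OC)c1[C@H]1C=[O+]c2c(cc(OC)c(OC)c2OC)C1 | intermediate
13 | (3S)-6,7,8-trimethoxy-3-(2,3,4,6-tetramethoxyphenyl)-3,4-dihydro-2H-chromene | COc1cc(OC)c(OC)c(OC)c1[C@H]1COc2c(cc(OC)c(OC)c2OC)C1 | intermediate
14 | 5'-lithio derivative of 13 (not isolated) | COc1c([Li])c(OC)c(OC)c(OC)c1[C@H]1COc2c(cc(OC)c(OC)c2OC)C1 | intermediate
15 | dimethyl 5'-boronate of 13 (not isolated) | COc1c(B(OC)OC)c(OC)c(OC)c(OC)c1[C@H]1COc2c(cc(OC)c(OC)c2OC)C1 | intermediate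
16 | 2,3,4,6-tetramethoxy-5-[(3S)-6,7,8-trimethoxy-3,4-dihydro-2H-chromen-3-yl]phenol | COc1c(O)c(OC)c(OC)c(OC)c1[C@H]1COc2c(cc(OC)c(OC)c2OC)C1 | intermediate
17 | 2,3,5-trimethoxy-6-[(3S)-6,7,8-trimethoxy-3,4-dihydro-2H-chromen-3-yl]cyclohexa-2,5-diene-1,4-dione | COC1=C(OC)C(=O)C([C@H]2COc3c(cc(OC)c(OC)c3OC)C2)=C(OC)C1=O | target

Total step count: 8
Longest linear sequence: 6 steps (steps 1, 2, 5, 6, 7, 8; the branch through steps 3 and 4 is equally long)

Steps most likely to fail

Step 5. The quinone methide may alkylate the secondary-amine catalyst irreversibly or oligomerise before the enamine captures it, or the alpha-aryl stereocentre may erode by enolisation under the basic amine conditions. The fallback moves to the carboxylic acid oxidation level and a tertiary-amine catalyst, which can add to the quinone methide only reversibly. It sets out from aldehyde 4, which is oxidised (Pinnick oxidation: NaClO2, NaH2PO4, 2-methylbut-2-ene, t-BuOH/H2O) to 2-(2,3,4,6-tetramethoxyphenyl)acetic acid F1. Pivaloyl chloride and i-Pr2NEt in CH2Cl2 convert F1 in the flask into the mixed anhydride 2-(2,3,4,6-tetramethoxyphenyl)acetic pivalic anhydride F2. With the isothiourea HyperBTM (10 mol%; the enantiomer that leads to the 3S lactone, expected to be the (2R,3S) form on the usual facial model) F2 gives the C1-ammonium enolate, which adds to quinone methide 8 released from salt 7 by i-Pr2NEt. Lactonisation by the phenoxide turns the catalyst over and should give (3S)-6,7,8-trimethoxy-3-(2,3,4,6-tetramethoxyphenyl)chroman-2-one F3. Reduction with i-Bu2AlH (CH2Cl2, −78 °C) then returns to the route at lactol 11.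

Step 6. The oxocarbenium ion may lose the C3 proton to an enol ether and be reprotonated, which would scramble C3, if hydride transfer is slow. The fallback avoids any cation next to C3. It sets out from lactol 11, which is reduced through its open form with NaBH4 (MeOH, 0 °C) to 6-[(2S)-3-hydroxy-2-(2,3,4,6-tetramethoxyphenyl)propyl]-2,3,4-trimethoxyphenol F4. Mitsunobu etherification (PPh3, DIAD, THF, 0 °C) closes ring C by SN2 attack of the phenol at the primary carbon and returns to the route at isoflavan 13.

Step 7. Metalation may compete at the ring A C–H or the benzylic C4 position, base may open the pyran ring by beta-elimination, or peroxide may over-oxidise the electron-rich phenol. The fallback replaces directed metalation by electrophilic substitution and cross-coupling. It sets out from isoflavan 13, which is brominated with NBS (MeCN, 0 °C) at C5' of ring B, the most nucleophilic arene position (ortho, ortho and para to three methoxy groups), to give (3S)-3-(3-bromo-2,4,5,6-tetramethoxyphenyl)-6,7,8-trimethoxy-3,4-dihydro-2H-chromene F5. Hydroxylation of F5 (Pd2(dba)3, t-BuXPhos, KOH, dioxane/H2O, 100 °C) returns to the route at phenol 16.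

Further compounds
F1 | step 5 | 2-(2,3,4,6-tetramethoxyphenyl)acetic acid | OC(=O)Cc1c(OC)cc(OC)c(OC)c1OC
F2 | step 5 | 2-(2,3,4,6-tetramethoxyphenyl)acetic pivalic anhydride | CC(C)(C)C(=O)OC(=O)Cc1c(OC)cc(OC)c(OC)c1OC
F3 | step 5 | (3S)-6,7,8-trimethoxy-3-(2,3,4,6-tetramethoxyphenyl)chroman-2-one | COc1cc(OC)c(OC)c(OC)c1[C@H]1C(=O)Oc2c(cc(OC)c(OC)c2OC)C1
F4 | step 6 | 6-[(2S)-3-hydroxy-2-(2,3,4,6-tetramethoxyphenyl)propyl]-2,3,4-trimethoxyphenol | COc1cc(OC)c(OC)c(OC)c1[C@@H](CO)Cc1cc(OC)c(OC)c(OC)c1O
F5 | step 7 | (3S)-3-(3-bromo-2,4,5,6-tetramethoxyphenyl)-6,7,8-trimethoxy-3,4-dihydro-2H-chromene | COc1c(Br)c(OC)c(OC)c(OC)c1[C@H]1COc2c(cc(OC)c(OC)c2OC)C1
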